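## Structural features

The target is a drimane sesquiterpene joined to a quinone: a trans-fused decalin (ring A = C1–C5 and C10 with the gem-dimethyl carbon C4; ring B = C5–C10) whose C9 carries an exocyclic, fully substituted C9=C11 alkene bearing chlorine and a 6-methoxy-1,4-benzoquinon-2-yl group. There are three stereocentres: the vicinal ring-fusion pair C5 (H, S) and C10 (quaternary, methyl, S), and C8 (S), which stands next to the sp2 carbon C9. The C8 methyl group is cis to the C10 methyl group, that is axial, where it avoids allylic 1,3-strain with the chlorine. The alkene is E: chlorine lies on the C8 side and the quinone on the side of the quaternary C10. The quinone (bases, nucleophiles, hydrides, hydrogenation) and the alkenyl chloride (hydrogenolysis) are the fragile groups, so the quinone should be unmasked last from a 2,3,5-trimethoxyphenyl ring. The real difficulty is twofold: making the crowded chloroalkene with one geometry between C10 and C8, and setting C5/C10 in absolute terms without a chiral-pool decalin. The key step exploits the vicinal C5–C10 pair of ring A: this bond, with one C–H end and one quaternary end, is the σ bond formed in a [3,3] shift inside a δ-lactone whose carbinol carbon becomes C2. One oxygen-bearing stereocentre and a Z enyne are thereby translated into both ring-fusion centres and into ring A itself.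

## Logic of the disconnections

29 ⇒ 28. The two quinone carbonyl groups are traced back to the para pair of methoxy groups of an arene (two O–CH3 bonds restored). The quinone would not survive hydrides, bases, copper hydride or diimide, so it is carried as an arene; 28 then holds only robust functions. The forward oxidation must give the para- and not the ortho-quinone and must spare the chloroalkene.

28 ⇒ 27 ⇒ 25. The C8–H and C12–H bonds (and the C1–H/C2–H pair) are removed to reach 27, and the C8=C12 bond is traced to the C8–O bond of 25. C8 is set last because hydrogen can then be delivered to an exocyclic methylene from the α face, opposite the axial C10 methyl, and because the ring-A alkene can be removed in the same operation. The forward reduction must leave the tetrasubstituted chloroalkene and its C–Cl bond alone, and the elimination must run towards the methyl group.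

25 ⇒ 24. Ring B is opened at C8–C9, and the C11–Cl bond is removed with it. Both bonds can form in one cationic event in which a ketone is the electrophile, the aryl alkyne the nucleophile and the metal alkoxide on C8 the chloride donor. The bicyclic chloroalkene becomes a monocyclic ketone carrying only C5 and C10. The forward step must make C9 (not C11) the attacking carbon and must deliver chloride on the C8 side.

24 ⇒ 23 ⇒ 21 + 22, and 21 ⇒ 20 ⇒ 19. The C6–C7 bond is cut (as a C6=C7 olefination), so C7, C8 and the C8 methyl come from 22, and the C6 oxidation level is adjusted back to the carboxyl of 19. This returns directly to the rearrangement product. The forward olefination must work on an aldehyde flanked by two fully substituted carbons without epimerising C5, and the conjugate reduction must spare the alkyne and the ring alkene.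

19 ⇒ 16 (key disconnection). The C5–C10 bond is cut and the C2–O bond restored, which reopens ring A to a δ-lactone. Two contiguous stereocentres, one of them quaternary, are exchanged for one carbinol centre and one alkene geometry. The forward step demands a boat transition state, a geometrically pure Z enyne and clean enolisation.

16 ⇒ 11 + 15. The sp–sp2 bond C9–C10 is cut. This joins two fragments of similar size late, by a coupling that keeps alkene geometry. It requires an alkenyl iodide of secure Z geometry and mild conditions for the allylic lactone.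

11 ⇒ 9 ⇒ 6. The C10–I and C1–H bonds are traced to an alkyne, and the lactone carbonyl to a primary alcohol. A hydroalumination directed by the propargylic alkoxide is stereospecifically trans, so the alkene geometry becomes a consequence of mechanism. An ylide-based iodo-olefination of an α-acyloxy aldehyde would leave both the geometry and the carbinol configuration less secure. The price is that the hydride also reduces the lactone, so the carboxyl level has to be restored by a selective oxidation.

6 ⇒ 4 ⇒ 2 + 3 ⇒ 1. The C2–H bond is traced to a ketone, the C1–C2 bond to an acylation of 3, and the amide to the ring opening of 1. One catalytic asymmetric reduction then sets the only stereocentre that the route has to create from nothing, and a symmetrical, cheap 1 supplies C3–C6 with the gem-dimethyl group. The forward steps need high enantioselectivity and mono-addition.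

15 ⇒ 14 ⇒ 13 ⇒ 12. The terminal alkyne carbon (C9) is removed to leave the aldehyde carbon C11, then one O–CH3 bond, then the aryl C–O bond para to the phenol is traced to a C–Br bond. The oxygenation pattern is thus reached from 12 by routine steps. The methoxylation must work on an electron-rich bromide.

## Other disconnections considered

Alternative 1: The cut is C8–C9 together with C11–aryl, with chlorine introduced afterwards in place of boron. Forward, the lithium acetylide of the ring-A alkyne ketal A2 would be added to the aryl pinacol boronate A3. Me3SiOTf would then ionise the C8 ketal, C9 would attack the oxocarbenium ion, and the aryl group would shift from boron to C11 anti to the new C8–C9 bond. The product would be the alkenyl boronate A1 with boron on the C8 side.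
- In its favour: ring B, two C–C bonds and the tetrasubstituted alkene arise in one operation. The geometry follows from a stereospecific 1,2-shift; on this point the alternative is better than the chosen plan, where geometry rests on chloride delivery from titanium. The arene also enters late and convergently.
- Against it here: A2 still needs the C5/C10 pair, so a ring-A synthesis such as the lactone ring contraction is required anyway. This makes it an alternative to step 15 rather than to the key step. The borate must form next to the quaternary C10 with an ortho-substituted arylboron partner, and boron at a flanked tetrasubstituted position must still be exchanged for chlorine.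
- Equal: the C8 methoxy group must be eliminated and C8 reduced, the same endgame problem as in the chosen plan.
- Step economy: about equal. The Sonogashira step is saved, but ketal formation and the boron-to-chlorine exchange are added.

Alternative 2: The cut is C9–C11 and C11–aryl on a preformed decalin. Forward, zerovalent palladium from Pd(OAc)2 and 1,1'-bis(diphenylphosphino)ferrocene would insert into the C9–O bond of the enol triflate A5, take up carbon monoxide, and couple the acyl group with the boronic acid A6. The product would be the aryl enone A4.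
- In its favour: the decalin with C5 and C10 could come from the chiral pool, so neither an asymmetric step nor a ring construction would be needed. On access to the carbon skeleton this alternative is better than the chosen plan, and the coupling type is robust.
- Against it here: A4 has the alkene at C8=C9 and oxygen at C11. The target needs the alkene at C9=C11, chlorine in place of oxygen with one geometry, and a defined C8. No stereocontrolled way from A4 to that array is evident; for example, the geometry of a tetrasubstituted enol derivative made by conjugate reduction is not controlled. Carbon monoxide insertion at a triflate next to C10 would also compete with direct coupling.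
- Comparison: the chosen plan answers the geometric problem in the ring-closing event itself. The alternative is shorter to the skeleton, but probably longer and less certain afterwards.

Alternative 3: The cut is C9–C10 (ring B is contracted retrosynthetically to a five-membered carbinol) and C11–Cl. Forward, PdCl2(MeCN)2 would activate the alkyne of the alkynyl hydrindanol A8, and C10 would migrate from C8 to C9 anti to palladium while C8 becomes a ketone. CuCl2 would then replace palladium at C11 by chlorine to give the β-chloro enone A7.
- In its favour: ring B, the C8 carbonyl, chlorine and the alkene geometry would all come from one step with mechanism-dictated geometry, which is better than the chosen plan on that point. The quaternary C10 is a good migrating group and keeps its configuration. Methylenation of the C8 ketone would give the exocyclic alkene without any regiochemical question, which is better than the elimination of step 16.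
- Against it here: A8 requires a trans-hydrindanone with the C5/C10 pair and the gem-dimethyl group, whose enantioselective synthesis is a task of about the size of the chosen lactone route. Migration of C7, or simple chloropalladation, could compete. CuCl2 meets an electron-rich arene, and the β-chloro enone is open to addition–elimination.
- Comparison: step economy is similar. The alternative has the surer geometry; the chosen plan has the simpler origin of ring A and of the absolute configuration, from an achiral anhydride and one catalytic reduction.

Key step: step 10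

Remarks on the chemistry (assumptions):
- Drimane numbering (C1–C12) is used for the atoms of all intermediates.
- The ring contraction gives the C5/C10 configuration of the target only from the (6R) lactone with the Z enyne, so the precursor is specified as such.
- The carboxyl carbon of 19 is C6, so the chain to the C8 ketone needs three further carbons (C7, C8 and the C8 methyl).
- 12 is taken as a commercial compound (it is also one bromination away from o-vanillin).
- 25 is drawn as the 8α-hydroxy epimer expected from chloride delivery by the titanium alkoxide.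

## Route

Step 1
Reactants: 1 3,3-dimethylglutaric anhydride
Product: 2 5-[methoxy(methyl)amino]-3,3-dimethyl-5-oxopentanoic acid
Conditions: MeNH(OMe)·HCl, pyridine, CH2Cl2, 0 °C to rt
Reagents that add atoms: N,O-dimethylhydroxylamine hydrochloride, SMILES CNOC.Cl
Why: Aminolysis of a symmetrical cyclic anhydride can only give the mono-amide acid, so the Weinreb amide and the future lactone carboxyl are differentiated in one step with the gem-dimethyl carbon C4 in place.

Step 2
Reactants: 2 5-[methoxy(methyl)amino]-3,3-dimethyl-5-oxopentanoic acid; 3 prop-1-yn-1-ylmagnesium bromide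
Product: 4 3,3-dimethyl-5-oxooct-6-ynoic acid
Conditions: 3 (2.5 equiv), THF, −20 °C to rt; 1 M HCl
Reagents that add atoms: none
Why: Weinreb ketone synthesis: one equivalent of 3 is spent on the acid, the next adds to the amide, and the magnesium chelate of the adduct persists until work-up, so the alkynyl ketone is not attacked again.

Step 3
Reactants: 4 3,3-dimethyl-5-oxooct-6-ynoic acid
Product: 6 (6R)-4,4-dimethyl-6-(prop-1-yn-1-yl)oxan-2-one, via hydroxy acid 5 (not isolated)
Conditions: RuCl[(R,R)-TsDPEN](p-cymene) (1 mol%), HCO2H/Et3N (5:2), CH2Cl2, rt; TsOH (cat.), toluene, rt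
Reagents that add atoms: none
Why: Noyori asymmetric transfer hydrogenation of an alkynyl ketone: with the (R,R) ligand, hydride should reach the face that gives the (R)-propargylic alcohol (the alkyne takes the place of the aryl group in the usual model), which sets C2. The hydroxy acid 5 then closes to the δ-lactone, helped by the gem-dimethyl group.

Step 4
Reactants: 6 (6R)-4,4-dimethyl-6-(prop-1-yn-1-yl)oxan-2-one
Product: 9 (5R,6Z)-7-iodo-3,3-dimethyloct-6-ene-1,5-diol, via ynediol 7 (not isolated), via alkenylalanate 8 (not isolated)
Conditions: NaAlH2(OCH2CH2OCH3)2 (4 equiv), THF, 0 °C to rt; I2, THF, −78 to 0 °C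
Reagents that add atoms: iodine, SMILES II; sodium bis(2-methoxyethoxy)aluminium dihydride, SMILES [Na+].[AlH2-](OCCOC)OCCOC (its aluminium and alkoxy groups remain in 8 only)
Why: The hydride first reduces the lactone to the diol alkoxide 7; the propargylic alkoxide then directs a trans-hydroalumination that puts hydrogen on C1 and aluminium on C10 in the five-membered alanate 8, and iodine replaces aluminium with retention. The Z iodoalkene (iodine cis to the carbinol carbon) is thus formed stereospecifically and C2 is untouched.

Step 5
Reactants: 9 (5R,6Z)-7-iodo-3,3-dimethyloct-6-ene-1,5-diol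
Product: 11 (6R)-6-[(1Z)-2-iodoprop-1-en-1-yl]-4,4-dimethyloxan-2-one, via lactol 10 (not isolated)
Conditions: TEMPO (0.2 equiv), PhI(OAc)2 (2.5 equiv), CH2Cl2, rt
Reagents that add atoms: none
Why: Oxoammonium (TEMPO) oxidation is selective for the primary alcohol; the aldehyde is trapped by the secondary hydroxyl as lactol 10, which is oxidised on to the lactone (oxidative lactonisation of a 1,5-diol). The allylic alcohol and the iodoalkene are not touched.

Step 6
Reactants: 12 5-bromo-2-hydroxy-3-methoxybenzaldehyde
Product: 13 2-hydroxy-3,5-dimethoxybenzaldehyde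
Conditions: NaOMe (5 equiv), CuCl (0.3 equiv), MeOH/DMF, 110 °C; aq. HCl
Reagents that add atoms: sodium methoxide, SMILES C[O-].[Na+]
Why: Ullmann-type copper-catalysed methoxylation of the aryl bromide; the substrate reacts as its phenoxide, which protects the aldehyde, as in the classical conversion of bromophenol aldehydes into methoxyphenol aldehydes.

Step 7
Reactants: 13 2-hydroxy-3,5-dimethoxybenzaldehyde
Product: 14 2,3,5-trimethoxybenzaldehyde
Conditions: MeI, K2CO3, DMF, rt
Reagents that add atoms: iodomethane, SMILES CI
Why: Williamson O-methylation of the phenol.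

Step 8
Reactants: 14 2,3,5-trimethoxybenzaldehyde
Product: 15 1-ethynyl-2,3,5-trimethoxybenzene
Conditions: MeC(O)C(N2)P(O)(OMe)2, K2CO3, MeOH, rt
Reagents that add atoms: dimethyl (1-diazo-2-oxopropyl)phosphonate, SMILES CC(=O)C(=[N+]=[N-])P(=O)(OC)OC
Why: Seyferth–Gilbert homologation with the Ohira–Bestmann reagent: the diazomethylphosphonate anion formed by methanolysis olefinates the aldehyde, and the diazoalkene loses N2 with a 1,2-shift to the terminal alkyne. The conditions suit an electron-rich, non-enolisable aldehyde.

Step 9
Reactants: 11 (6R)-6-[(1Z)-2-iodoprop-1-en-1-yl]-4,4-dimethyloxan-2-one; 15 1-ethynyl-2,3,5-trimethoxybenzene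
Product: 16 (6R)-4,4-dimethyl-6-[(1Z)-2-methyl-4-(2,3,5-trimethoxyphenyl)but-1-en-3-yn-1-yl]oxan-2-one
Conditions: PdCl2(PPh3)2 (3 mol%), CuI (6 mol%), Et3N, THF, rt
Reagents that add atoms: none
Why: Sonogashira coupling: oxidative addition of zerovalent palladium into the alkenyl iodide and reductive elimination both go with retention, so the Z geometry passes into the enyne. Room temperature keeps the allylic lactone C–O bond from ionising.

Step 10
Reactants: 16 (6R)-4,4-dimethyl-6-[(1Z)-2-methyl-4-(2,3,5-trimethoxyphenyl)but-1-en-3-yn-1-yl]oxan-2-one
Product: 19 (1S,2S)-2,6,6-trimethyl-2-[(2,3,5-trimethoxyphenyl)ethynyl]cyclohex-3-ene-1-carboxylic acid, via silyl ketene acetal 17 (not isolated), via silyl ester 18 (not isolated)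
Conditions: LiN(iPr)2, tBuMe2SiCl, DMPU, THF, −78 °C; toluene, 105 °C; 1 M HCl, THF, 0 °C
Reagents that add atoms: tert-butyldimethylsilyl chloride, SMILES CC(C)(C)[Si](C)(C)Cl (the silyl group is carried by 17 and 18 only)
Why: Kinetic deprotonation at C5 with silylation gives the cyclic silyl ketene acetal 17, whose enol ether geometry is fixed by the ring. On heating, a concerted suprafacial [3,3] shift forms C5–C10 and breaks C2–O while the C1=C2 alkene appears; the closest known reaction type is the Ireland–Claisen ring contraction of 6-alkenyl δ-lactones to cyclohexenecarboxylic acids. Ring A closes in this way as a six-membered carbocycle through a pericyclic (not a polar, Baldwin-type) closure in which the lactone α-carbon bonds to the far end of the exocyclic alkene. Because C5 and C2 are tied by the two-atom C4–C3 bridge, the six reacting atoms can only adopt a boat (a bicyclo[2.2.2]octane-like array). C5 is controlled by C2: the enyne arm on the (R)-carbinol carbon can reach only one face of the ketene acetal, so the new bond is made on that face. C10 is controlled by the alkene geometry: in the boat the substituent cis to C2 (the alkyne) points towards the C3–C4 bridge and ends trans to the carboxyl group, while the methyl group ends cis to it. The step needs complete transfer of chirality from C2 to C5 and C10; the enforced boat, the stereospecifically made Z enyne and the slim alkyne in the crowded inside position next to the gem-dimethyl carbon secure it. Hydrolysis of the silyl ester 18 on work-up gives 19.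

Step 11
Reactants: 19 (1S,2S)-2,6,6-trimethyl-2-[(2,3,5-trimethoxyphenyl)ethynyl]cyclohex-3-ene-1-carboxylic acid
Product: 20 {(1S,2S)-2,6,6-trimethyl-2-[(2,3,5-trimethoxyphenyl)ethynyl]cyclohex-3-en-1-yl}methanol
Conditions: LiAlH4, THF, 0 °C to reflux
Reagents that add atoms: none
Why: Hydride reduction of the hindered acid to the primary alcohol; the isolated alkene, the internal alkyne and the aryl ethers are inert, and C5 cannot epimerise at this oxidation level.

Step 12
Reactants: 20 {(1S,2S)-2,6,6-trimethyl-2-[(2,3,5-trimethoxyphenyl)ethynyl]cyclohex-3-en-1-yl}methanol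
Product: 21 (1S,2S)-2,6,6-trimethyl-2-[(2,3,5-trimethoxyphenyl)ethynyl]cyclohex-3-ene-1-carbaldehyde
Conditions: Dess–Martin periodinane, CH2Cl2, 0 °C to rt
Reagents that add atoms: none
Why: Dess–Martin oxidation stops at the aldehyde under nearly neutral conditions, which matters because C5 is now α to a carbonyl group.

Step 13
Reactants: 21 (1S,2S)-2,6,6-trimethyl-2-[(2,3,5-trimethoxyphenyl)ethynyl]cyclohex-3-ene-1-carbaldehyde; 22 dimethyl (2-oxopropyl)phosphonate
Product: 23 (3E)-4-{(1S,2S)-2,6,6-trimethyl-2-[(2,3,5-trimethoxyphenyl)ethynyl]cyclohex-3-en-1-yl}but-3-en-2-one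
Conditions: Ba(OH)2, THF/H2O (40:1), rt
Reagents that add atoms: none
Why: Horner–Wadsworth–Emmons olefination with a β-ketophosphonate gives the E enone and adds the three carbons C7, C8 and the C8 methyl. The small phosphonate anion is chosen because the aldehyde stands between two fully substituted carbons, and the weak base limits enolisation at C5.

Step 14
Reactants: 23 (3E)-4-{(1S,2S)-2,6,6-trimethyl-2-[(2,3,5-trimethoxyphenyl)ethynyl]cyclohex-3-en-1-yl}but-3-en-2-one
Product: 24 4-{(1S,2S)-2,6,6-trimethyl-2-[(2,3,5-trimethoxyphenyl)ethynyl]cyclohex-3-en-1-yl}butan-2-one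
Conditions: [(Ph3P)CuH]6 (0.4 equiv), H2O (2 equiv), benzene, rt
Reagents that add atoms: none
Why: Conjugate reduction by the phosphine-stabilised copper hydride: hydride adds to C6 of the enone and the copper enolate is protonated by water. The unactivated ring alkene and the hindered internal alkyne should not react at room temperature.

Step 15
Reactants: 24 4-{(1S,2S)-2,6,6-trimethyl-2-[(2,3,5-trimethoxyphenyl)ethynyl]cyclohex-3-en-1-yl}butan-2-one
Product: 25 (5S,8R,10S)-11-chloro-11-(2,3,5-trimethoxyphenyl)drima-1,9(11)-dien-8-ol (8α-OH, 8β-methyl; chlorine on the C8 side of C9=C11, descriptor Z here because C8 bears oxygen)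
Conditions: TiCl4 (1.5 equiv), CH2Cl2, −78 to −40 °C; aq. NaHCO3
Reagents that add atoms: titanium tetrachloride, SMILES Cl[Ti](Cl)(Cl)Cl
Why: Prins-type alkyne–ketone cyclisation: the TiCl4-activated ketone is attacked by C9 (6-exo-dig with respect to the alkyne, the mode that places the vinyl cation at C11 next to the electron-rich arene), and the cation is captured by chloride from the titanium alkoxide on C8. This should put chlorine on the C8 side and the aryl group on the C10 side. The trans C5/C10 relationship places both ring-B arms equatorial, so the trans-decalin closes without strain.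

Step 16
Reactants: 25 (5S,8R,10S)-11-chloro-11-(2,3,5-trimethoxyphenyl)drima-1,9(11)-dien-8-ol
Product: 27 (5S,10S,9(11)E)-11-chloro-11-(2,3,5-trimethoxyphenyl)drima-1,8(12),9(11)-triene, via chlorosulfite 26 (not isolated)
Conditions: SOCl2 (1.5 equiv), pyridine (6 equiv), CH2Cl2, −78 to −30 °C
Reagents that add atoms: thionyl chloride, SMILES O=S(Cl)Cl (retained in 26 only)
Why: The tertiary alcohol is converted into the chlorosulfite 26 and eliminated by pyridine (E2). With the leaving group equatorial no ring hydrogen is antiperiplanar, so the proton is taken from the methyl group and the exocyclic 8(12)-alkene results, the behaviour known for 8α-hydroxydrimanes. The low temperature is meant to suppress ionisation of the allylic system.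

Step 17
Reactants: 27 (5S,10S,9(11)E)-11-chloro-11-(2,3,5-trimethoxyphenyl)drima-1,8(12),9(11)-triene
Product: 28 (5S,8S,10S,9(11)E)-11-chloro-11-(2,3,5-trimethoxyphenyl)drim-9(11)-ene
Conditions: 2-O2NC6H4SO2NHNH2 (excess, in portions), Et3N, CH2Cl2, rt
Reagents that add atoms: none
Why: Diimide reduction: concerted syn transfer of H2 to the cis-disubstituted ring-A alkene and the 1,1-disubstituted exocyclic alkene; diimide cannot add 1,4 across the diene, does not cleave C–Cl and does not reduce the tetrasubstituted C9=C11 bond. Hydrogen reaches C8 from the α face, opposite the axial C10 methyl group, which gives the 8β-methyl (8S) centre; this is also the arrangement that avoids allylic strain with chlorine.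

Step 18
Reactants: 28 (5S,8S,10S,9(11)E)-11-chloro-11-(2,3,5-trimethoxyphenyl)drim-9(11)-ene
Product: 29 2-{(E)-chloro[(2S,4aS,8aS)-2,5,5,8a-tetramethyloctahydronaphthalen-1(2H)-ylidene]methyl}-6-methoxycyclohexa-2,5-diene-1,4-dione (target)
Conditions: (NH4)2Ce(NO3)6 (2.5 equiv), MeCN/H2O, 0 °C
Reagents that add atoms: water, SMILES O
Why: Oxidative demethylation of the para-dimethoxy pair by tetravalent cerium (two one-electron oxidations, water attacking the ring carbons and methanol leaving) gives the 1,4-quinone and keeps the third methoxy group. The twisted, chlorine-bearing alkene is a poor electron donor and should survive.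

## Compound list

1 | 3,3-dimethylglutaric anhydride (4,4-dimethyloxane-2,6-dione) | O=C1CC(C)(C)CC(=O)O1 | starting material
2 | 5-[methoxy(methyl)amino]-3,3-dimethyl-5-oxopentanoic acid | CON(C)C(=O)CC(C)(C)CC(=O)O | intermediate
3 | prop-1-yn-1-ylmagnesium bromide | CC#C[Mg]Br | starting material
4 | 3,3-dimethyl-5-oxooct-6-ynoic acid | CC#CC(=O)CC(C)(C)CC(=O)O | intermediate
5 | (5R)-5-hydroxy-3,3-dimethyloct-6-ynoic acid | OC(=O)CC(C)(C)C[C@@H](O)C#CC | intermediate (not isolated)
6 | (6R)-4,4-dimethyl-6-(prop-1-yn-1-yl)oxan-2-one | O=C1CC(C)(C)C[C@@H](O1)C#CC | intermediate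
7 | (5R)-3,3-dimethyloct-6-yne-1,5-diol (present as its aluminium alkoxide) | OCCC(C)(C)C[C@@H](O)C#CC | intermediate (not isolated)
8 | sodium (5R)-5-(4-hydroxy-2,2-dimethylbutyl)-2,2-bis(2-methoxyethoxy)-3-methyl-2,5-dihydro-1,2-oxaaluminol-2-uide (cyclic alkenylalanate; remote oxygen drawn as OH) | CC1=C[C@@H](CC(C)(C)CCO)O[Al-]1(OCCOC)OCCOC.[Na+] | intermediate (not isolated)
9 | (5R,6Z)-7-iodo-3,3-dimethyloct-6-ene-1,5-diol | OCCC(C)(C)C[C@@H](O)/C=C(/C)I | intermediate
10 | (6R)-6-[(1Z)-2-iodoprop-1-en-1-yl]-4,4-dimethyloxan-2-ol (both anomers) | OC1CC(C)(C)C[C@@H](O1)/C=C(/C)I | intermediate (not isolated)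
11 | (6R)-6-[(1Z)-2-iodoprop-1-en-1-yl]-4,4-dimethyloxan-2-one | O=C1CC(C)(C)C[C@@H](O1)/C=C(/C)I | intermediate
12 | 5-bromo-2-hydroxy-3-methoxybenzaldehyde | COc1cc(Br)cc(C=O)c1O | starting material
13 | 2-hydroxy-3,5-dimethoxybenzaldehyde | COc1cc(OC)c(O)c(C=O)c1 | intermediate
14 | 2,3,5-trimethoxybenzaldehyde | COc1cc(OC)c(OC)c(C=O)c1 | intermediate
15 | 1-ethynyl-2,3,5-trimethoxybenzene | COc1cc(OC)c(OC)c(C#C)c1 | intermediate
16 | (6R)-4,4-dimethyl-6-[(1Z)-2-methyl-4-(2,3,5-trimethoxyphenyl)but-1-en-3-yn-1-yl]oxan-2-one | O=C1CC(C)(C)C[C@@H](O1)/C=C(/C)C#Cc1cc(OC)cc(OC)c1OC | intermediate (key-step precursor)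
17 | tert-butyl({(2R)-4,4-dimethyl-2-[(1Z)-2-methyl-4-(2,3,5-trimethoxyphenyl)but-1-en-3-yn-1-yl]-3,4-dihydro-2H-pyran-6-yl}oxy)dimethylsilane | CC(C)(C)[Si](C)(C)OC1=CC(C)(C)C[C@@H](O1)/C=C(/C)C#Cc1cc(OC)cc(OC)c1OC | intermediate (not isolated)
18 | tert-butyldimethylsilyl (1S,2S)-2,6,6-trimethyl-2-[(2,3,5-trimethoxyphenyl)ethynyl]cyclohex-3-ene-1-carboxylate | CC(C)(C)[Si](C)(C)OC(=O)[C@H]1C(C)(C)CC=C[C@]1(C)C#Cc1cc(OC)cc(OC)c1OC | intermediate (not isolated)
19 | (1S,2S)-2,6,6-trimethyl-2-[(2,3,5-trimethoxyphenyl)ethynyl]cyclohex-3-ene-1-carboxylic acid | OC(=O)[C@H]1C(C)(C)CC=C[C@]1(C)C#Cc1cc(OC)cc(OC)c1OC | intermediate (key-step product)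
20 | {(1S,2S)-2,6,6-trimethyl-2-[(2,3,5-trimethoxyphenyl)ethynyl]cyclohex-3-en-1-yl}methanol | OC[C@H]1C(C)(C)CC=C[C@]1(C)C#Cc1cc(OC)cc(OC)c1OC | intermediate
21 | (1S,2S)-2,6,6-trimethyl-2-[(2,3,5-trimethoxyphenyl)ethynyl]cyclohex-3-ene-1-carbaldehyde | O=C[C@H]1C(C)(C)CC=C[C@]1(C)C#Cc1cc(OC)cc(OC)c1OC | intermediate
22 | dimethyl (2-oxopropyl)phosphonate | COP(=O)(OC)CC(C)=O | starting material
23 | (3E)-4-{(1S,2S)-2,6,6-trimethyl-2-[(2,3,5-trimethoxyphenyl)ethynyl]cyclohex-3-en-1-yl}but-3-en-2-one | CC(=O)/C=C/[C@H]1C(C)(C)CC=C[C@]1(C)C#Cc1cc(OC)cc(OC)c1OC | intermediate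
24 | 4-{(1S,2S)-2,6,6-trimethyl-2-[(2,3,5-trimethoxyphenyl)ethynyl]cyclohex-3-en-1-yl}butan-2-one | CC(=O)CC[C@H]1C(C)(C)CC=C[C@]1(C)C#Cc1cc(OC)cc(OC)c1OC | intermediate
25 | (5S,8R,10S,9(11)Z)-11-chloro-11-(2,3,5-trimethoxyphenyl)drima-1,9(11)-dien-8-ol (8α-OH, 8β-CH3, 5α-H, 10β-CH3; Cl on the C8 side) | COc1cc(OC)c(OC)c(c1)/C(Cl)=C2/[C@@](O)(C)CC[C@H]3C(C)(C)CC=C[C@]23C | intermediate
26 | chlorosulfite of 25 (8α-OS(O)Cl) | COc1cc(OC)c(OC)c(c1)/C(Cl)=C2/[C@@](OS(=O)Cl)(C)CC[C@H]3C(C)(C)CC=C[C@]23C | intermediate (not isolated)
27 | (5S,10S,9(11)E)-11-chloro-11-(2,3,5-trimethoxyphenyl)drima-1,8(12),9(11)-triene | COc1cc(OC)c(OC)c(c1)/C(Cl)=C2/C(=C)CC[C@H]3C(C)(C)CC=C[C@]23C | intermediate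
28 | (5S,8S,10S,9(11)E)-11-chloro-11-(2,3,5-trimethoxyphenyl)drim-9(11)-ene (8β-CH3) | COc1cc(OC)c(OC)c(c1)/C(Cl)=C2/[C@@H](C)CC[C@H]3C(C)(C)CCC[C@]23C | intermediate
29 | 2-{(E)-chloro[(2S,4aS,8aS)-2,5,5,8a-tetramethyloctahydronaphthalen-1(2H)-ylidene]methyl}-6-methoxycyclohexa-2,5-diene-1,4-dione | COC1=CC(=O)C=C(/C(Cl)=C2/[C@@H](C)CC[C@H]3C(C)(C)CCC[C@]23C)C1=O | target

## Step count and least certain steps

Total step count: 18. Longest linear sequence: 15 (steps 1–5 and 9–18); steps 6–8 are the three-step aryl branch that joins at step 9.

Step 10 (key step). The boat rearrangement has to join C5, next to the gem-dimethyl carbon, to a fully substituted alkene carbon. If this is slow, heterolysis of the allylic C2–O bond of the ketene acetal can outrun the concerted shift, because the resulting cation is stabilised through the enyne by the electron-rich arene. The consequences would be loss of chirality transfer, elimination, or scrambling of the alkene geometry. Fallback (rearrangement before arylation, from 11 back to 19):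
- Sonogashira coupling of 11 with ethynyltrimethylsilane would give (6R)-4,4-dimethyl-6-[(1Z)-2-methyl-4-(trimethylsilyl)but-1-en-3-yn-1-yl]oxan-2-one F1, in which the alkyne no longer carries a donor arene.
- The same enolisation, silylation and heating would give (1S,2S)-2,6,6-trimethyl-2-[(trimethylsilyl)ethynyl]cyclohex-3-ene-1-carboxylic acid F2.
- The aryl partner would be made separately: Dakin oxidation (H2O2, NaOH) of commercial 5-iodovanillin F3 to 2-iodo-6-methoxybenzene-1,4-diol F4, then O-methylation (MeI, K2CO3) to 1-iodo-2,3,5-trimethoxybenzene F5.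
- A desilylative Sonogashira coupling of F2 with F5 (PdCl2(PPh3)2, CuI, CsF, Et3N, DMF) would rejoin the route at 19.

Step 15. Chloride may be captured on the C10 side of the vinyl cation if internal delivery from titanium is lost, and the tertiary allylic titanium alkoxide may ionise once formed. Fallback (closure at the aldehyde oxidation level, from 21 back to 27):
- Wittig reaction of 21 with (triphenylphosphoranylidene)acetaldehyde would give (2E)-3-{(1S,2S)-2,6,6-trimethyl-2-[(2,3,5-trimethoxyphenyl)ethynyl]cyclohex-3-en-1-yl}prop-2-enal F6.
- Conjugate reduction with [(Ph3P)CuH]6 would give the saturated aldehyde 3-{(1S,2S)-2,6,6-trimethyl-2-[(2,3,5-trimethoxyphenyl)ethynyl]cyclohex-3-en-1-yl}propanal F7.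
- TiCl4 closure would give the secondary alcohol 11-chloro-11-(2,3,5-trimethoxyphenyl)-12-nordrima-1,9(11)-dien-8-ol F8. Its alkoxide is less prone to ionise, and the smaller C8 eases delivery of chloride.
- Dess–Martin oxidation would give the β-chloro enone 11-chloro-11-(2,3,5-trimethoxyphenyl)-12-nordrima-1,9(11)-dien-8-one F9.
- Wittig methylenation (Ph3P=CH2 from Ph3PCH3Br and KOtBu) would rejoin the route at 27, which also removes the elimination of step 16.

Step 16. The elimination may lose its regiocontrol and run into the ring towards C7, either because the C8 configuration of 25 is not the expected one or because the chlorosulfite reacts through an ion pair; chloride may also return to the allylic system. Fallback (from 25 back to 28):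
- Dehydration with the Burgess reagent in warm toluene, which eliminates through the ion pair towards the more substituted position, would give (5S,10S)-11-chloro-11-(2,3,5-trimethoxyphenyl)drima-1,7,9(11)-triene F10.
- Hydrogenation of F10 with H2 and [Ir(cod)(PCy3)(py)]PF6 in CH2Cl2, a catalyst able to reduce trisubstituted alkenes by cis addition from the α face, would give 28 directly.

Step 17. Reduction of the ring-A alkene, which stands next to the quaternary C10 and the aryl group, may be slow with diimide, so that the two alkenes are not reduced cleanly together; facial control at C8 could also be incomplete. Fallback (the two reductions separated, from 25 back to 28):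
- Hydrogenation of 25 with H2 and RhCl(PPh3)3, at a stage with no diene and only one reducible alkene, would give (5S,8R,10S)-11-chloro-11-(2,3,5-trimethoxyphenyl)drim-9(11)-en-8-ol F11.
- Elimination with SOCl2 and pyridine would give (5S,10S)-11-chloro-11-(2,3,5-trimethoxyphenyl)drima-8(12),9(11)-diene F12.
- Diimide then has only the exocyclic alkene to reduce and would give 28.

Step 13. Addition of the phosphonate anion to an aldehyde flanked by two fully substituted carbons may be slow, and during a long reaction C5 may epimerise through enolisation of the aldehyde or γ-deprotonation of the enone. Fallback (aldol addition and dehydration, from 21 back to 23):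
- The lithium enolate of acetone (LiN(iPr)2, acetone, THF, −78 °C), a small and strongly nucleophilic reagent, would add to 21 to give 4-hydroxy-4-{(1S,2S)-2,6,6-trimethyl-2-[(2,3,5-trimethoxyphenyl)ethynyl]cyclohex-3-en-1-yl}butan-2-one F13 (both carbinol epimers).
- Mesylation and elimination (MsCl, Et3N) would give 23.

## Further compounds

F1 | step 10 | (6R)-4,4-dimethyl-6-[(1Z)-2-methyl-4-(trimethylsilyl)but-1-en-3-yn-1-yl]oxan-2-one | O=C1CC(C)(C)C[C@@H](O1)/C=C(/C)C#C[Si](C)(C)C
F2 | step 10 | (1S,2S)-2,6,6-trimethyl-2-[(trimethylsilyl)ethynyl]cyclohex-3-ene-1-carboxylic acid | OC(=O)[C@H]1C(C)(C)CC=C[C@]1(C)C#C[Si](C)(C)C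
F3 | step 10 | 5-iodovanillin (4-hydroxy-3-iodo-5-methoxybenzaldehyde) | COc1cc(C=O)cc(I)c1O
F4 | step 10 | 2-iodo-6-methoxybenzene-1,4-diol | COc1cc(O)cc(I)c1O
F5 | step 10 | 1-iodo-2,3,5-trimethoxybenzene | COc1cc(OC)c(OC)c(I)c1
F6 | step 15 | (2E)-3-{(1S,2S)-2,6,6-trimethyl-2-[(2,3,5-trimethoxyphenyl)ethynyl]cyclohex-3-en-1-yl}prop-2-enal | O=C/C=C/[C@H]1C(C)(C)CC=C[C@]1(C)C#Cc1cc(OC)cc(OC)c1OC
F7 | step 15 | 3-{(1S,2S)-2,6,6-trimethyl-2-[(2,3,5-trimethoxyphenyl)ethynyl]cyclohex-3-en-1-yl}propanal | O=CCC[C@H]1C(C)(C)CC=C[C@]1(C)C#Cc1cc(OC)cc(OC)c1OC
F8 | step 15 | (5S,10S)-11-chloro-11-(2,3,5-trimethoxyphenyl)-12-nordrima-1,9(11)-dien-8-ol (Cl on the C8 side; C8 configuration open) | COc1cc(OC)c(OC)c(c1)/C(Cl)=C2/C(O)CC[C@H]3C(C)(C)CC=C[C@]23C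
F9 | step 15 | (5S,10S)-11-chloro-11-(2,3,5-trimethoxyphenyl)-12-nordrima-1,9(11)-dien-8-one (Cl on the C8 side) | COc1cc(OC)c(OC)c(c1)/C(Cl)=C2/C(=O)CC[C@H]3C(C)(C)CC=C[C@]23C
F10 | step 16 | (5S,10S,9(11)E)-11-chloro-11-(2,3,5-trimethoxyphenyl)drima-1,7,9(11)-triene | COc1cc(OC)c(OC)c(c1)/C(Cl)=C2/C(C)=CC[C@H]3C(C)(C)CC=C[C@]23C
F11 | step 17 | (5S,8R,10S)-11-chloro-11-(2,3,5-trimethoxyphenyl)drim-9(11)-en-8-ol (8α-OH; Cl on the C8 side) | COc1cc(OC)c(OC)c(c1)/C(Cl)=C2/[C@@](O)(C)CC[C@H]3C(C)(C)CCC[C@]23C
F12 | step 17 | (5S,10S,9(11)E)-11-chloro-11-(2,3,5-trimethoxyphenyl)drima-8(12),9(11)-diene | COc1cc(OC)c(OC)c(c1)/C(Cl)=C2/C(=C)CC[C@H]3C(C)(C)CCC[C@]23C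
F13 | step 13 | 4-hydroxy-4-{(1S,2S)-2,6,6-trimethyl-2-[(2,3,5-trimethoxyphenyl)ethynyl]cyclohex-3-en-1-yl}butan-2-one (carbinol epimers) | CC(=O)CC(O)[C@H]1C(C)(C)CC=C[C@]1(C)C#Cc1cc(OC)cc(OC)c1OC
A1 | alternative 1 | 2-[(5S,10S)-8-methoxy-11-(2,3,5-trimethoxyphenyl)drim-9(11)-en-11-yl]-4,4,5,5-tetramethyl-1,3,2-dioxaborolane (boron on the C8 side; C8 configuration immaterial) | COc1cc(OC)c(OC)c(c1)/C(B4OC(C)(C)C(C)(C)O4)=C2/[C@@](OC)(C)CC[C@H]3C(C)(C)CCC[C@]23C
A2 | alternative 1 | 4-[(1S,2S)-2-ethynyl-2,6,6-trimethylcyclohexyl]butan-2-one dimethyl ketal | COC(C)(OC)CC[C@H]1C(C)(C)CCC[C@]1(C)C#C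
A3 | alternative 1 | 4,4,5,5-tetramethyl-2-(2,3,5-trimethoxyphenyl)-1,3,2-dioxaborolane | COc1cc(OC)c(OC)c(c1)B1OC(C)(C)C(C)(C)O1
A4 | alternative 2 | (5S,10S)-11-(2,3,5-trimethoxyphenyl)drim-8-en-11-one | COc1cc(OC)c(OC)c(c1)C(=O)C2=C(C)CC[C@H]3C(C)(C)CCC[C@]23C
A5 | alternative 2 | (5S,10S)-11-nordrim-8-en-9-yl trifluoromethanesulfonate | FC(F)(F)S(=O)(=O)OC1=C(C)CC[C@H]2C(C)(C)CCC[C@]12C
A6 | alternative 2 | (2,3,5-trimethoxyphenyl)boronic acid | COc1cc(OC)c(OC)c(c1)B(O)O
A7 | alternative 3 | (5S,10S)-11-chloro-11-(2,3,5-trimethoxyphenyl)-12-nordrim-9(11)-en-8-one (Cl on the C8 side) | COc1cc(OC)c(OC)c(c1)/C(Cl)=C2/C(=O)CC[C@H]3C(C)(C)CCC[C@]23C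
A8 | alternative 3 | trans-fused 4,4,7a-trimethyl-1-[(2,3,5-trimethoxyphenyl)ethynyl]octahydro-1H-inden-1-ol (ring-fusion centres as in the target; carbinol configuration open) | COc1cc(OC)c(OC)c(c1)C#CC2(O)CC[C@H]3C(C)(C)CCC[C@]23C
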